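**Retrosynthetic overview** (locants are those of the target name given for compound 23)
- C11=C12 (E) comes from dehydration of a C11 carbinol; the C10–C11 bond and the C10 quaternary centre come from a chiral phosphoric acid allylboration joining a C16 ring aldehyde and a C16 allyl boronate.
- Ring aldehyde: the C13 methyl centre is set by organocatalytic transfer hydrogenation of an enal. The only ring (the cyclohexane) is closed early by a chiral Brønsted acid cation–ene cycloisomerisation of an achiral trienenitrile, which sets both ring stereocentres and the exocyclic olefin.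
- Trienenitrile: from an allylic bromide, a silylpropyne, butenone and a cyanomethylphosphonate; carboalumination fixes the E trisubstituted olefin.
- Allyl boronate: from farnesyl acetate by terminal allylic oxidation, copper-catalysed SN2' methylation (remote C3 methyl centre) and borylation.

Assumption: 1-bromo-2,3-dimethylbut-2-ene, (2E,6E)-farnesyl acetate and both antipodes of each chiral catalyst are purchasable; the antipode named follows the closest precedent and is exchanged for its mirror image if the first run shows the opposite sense.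

**Step 1**
Reactants: 1 1-bromo-2,3-dimethylbut-2-ene; 2 trimethyl(prop-1-yn-1-yl)silane
Product: 4 5,6-dimethylhept-5-en-1-yne, via TMS-capped enyne 3 (not isolated)
Conditions: 2, n-BuLi, THF, −78 to −20 °C; 1, −78 °C to rt; then K2CO3, MeOH, rt
Reagents that add atoms: none
Why: Propargylic lithiation of the silylpropyne and SN2 alkylation by the primary allylic bromide (SN2' would have to attack a fully substituted carbon) build the 1,5-enyne, and methanolysis in the same pot removes the silyl cap; no stereocentre is formed.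

**Step 2**
Reactants: 4 5,6-dimethylhept-5-en-1-yne; 5 but-3-en-2-one
Product: 7 (5E)-6,9,10-trimethylundeca-5,9-dien-2-one, via alkenylalane 6 (not isolated)
Conditions: Me3Al (2 equiv), Cp2ZrCl2 (20 mol %), CH2Cl2, 0 °C to rt; excess Me3Al removed in vacuo; 5, Et2O/hexane, −30 °C to rt; aq. NH4Cl
Reagents that add atoms: trimethylaluminium, C[Al](C)C
Why: Zirconium-catalysed Negishi carboalumination adds CH3 and Al syn across the terminal alkyne, and the alkenylalane then transfers its alkenyl group 1,4 to the s-cis enone with retention, which fixes the E trisubstituted olefin.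

**Step 3**
Reactants: 7 (5E)-6,9,10-trimethylundeca-5,9-dien-2-one; 8 diethyl (cyanomethyl)phosphonate
Product: 9 (2E,6E)-3,7,10,11-tetramethyldodeca-2,6,10-trienenitrile
Conditions: NaH, THF, 0 °C to rt; 2E isomer separated from the minor 2Z isomer on silica
Reagents that add atoms: none
Why: Horner–Wadsworth–Emmons olefination of the methyl ketone gives the conjugated nitrile (2E/2Z about 3:1), an electron-poor chain end that cannot intercept the cation generated in step 4.

**Step 4**
Reactants: 9 (2E,6E)-3,7,10,11-tetramethyldodeca-2,6,10-trienenitrile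
Product: 10 (2E)-3-methyl-5-[(1R,3R)-2,2,3-trimethyl-6-methylidenecyclohexyl]pent-2-enenitrile
Conditions: (S,S)-IDPi Brønsted acid (BINOL-derived imidodiphosphorimidate, N–SO2CF3 arms, bulky 3,3'-aryl walls; 5 mol %), (CF3)3COH/toluene 1:4, −40 °C, quenched with Et3N at about 85 % conversion; AgNO3–silica chromatography
Reagents that add atoms: none
Why: Proposed new method: the confined chiral acid protonates the tetrasubstituted C10=C11 olefin (the most basic site) at C10 on one enantiotopic face while the E C6=C7 olefin attacks C11 anti through a catalyst-enforced chair, so the new C10–H is equatorial, the C10 methyl axial and the side chain equatorial (1,3-trans, 1R,3R), and the ion-paired tertiary C7 cation is then deprotonated at its exposed methyl group by the bulky conjugate base (the only base present, the axial ring C–H bonds being shielded by the gem-dimethyl group and the side chain) to give the exocyclic olefin and return the acid; the closest known reactions are IDPi-catalysed proton-initiated polyene cyclisation with heteroatom termination, IDPi-catalysed carbonyl–ene cyclisation and the Brønsted acid cyclisation of pseudoirones, none of which combines enantioselective protonation of a tetrasubstituted olefin with exo-selective deprotonative (ene-type) termination.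

**Step 5**
Reactants: 10 (2E)-3-methyl-5-[(1R,3R)-2,2,3-trimethyl-6-methylidenecyclohexyl]pent-2-enenitrile
Product: 12 (2E)-3-methyl-5-[(1R,3R)-2,2,3-trimethyl-6-methylidenecyclohexyl]pent-2-enal, via N-aluminoimine 11 (not isolated)
Conditions: i-Bu2AlH (1.2 equiv), toluene, −78 °C; then aq. tartaric acid, rt
Reagents that add atoms: water, O
Why: Partial reduction of the nitrile by i-Bu2AlH stops at the N-aluminoimine (1,2-hydride addition), which hydrolyses to the enal on work-up without touching the isolated olefins or the ring stereocentres.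

**Step 6**
Reactants: 12 (2E)-3-methyl-5-[(1R,3R)-2,2,3-trimethyl-6-methylidenecyclohexyl]pent-2-enal
Product: 13 (3S)-3-methyl-5-[(1R,3R)-2,2,3-trimethyl-6-methylidenecyclohexyl]pentanal
Conditions: morpholine (20 mol %), (S)-TRIP (20 mol %), Hantzsch ester (1.1 equiv), dioxane, 50 °C
Reagents that add atoms: none
Why: Counteranion-directed iminium transfer hydrogenation (the organocatalytic conjugate reduction used for citral and farnesal) delivers hydride from the Hantzsch ester to the Re face of C3 of the iminium ion paired with the chiral phosphate, setting 3S (about 95:5 expected).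

**Step 7**
Reactants: 14 (2E,6E)-3,7,11-trimethyldodeca-2,6,10-trien-1-yl acetate (farnesyl acetate)
Product: 15 (2E,6E,10E)-12-hydroxy-3,7,11-trimethyldodeca-2,6,10-trien-1-yl acetate
Conditions: SeO2 (0.3 equiv), t-BuOOH (3 equiv), salicylic acid (0.1 equiv), CH2Cl2, rt, to about 60 % conversion, 14 recycled
Reagents that add atoms: tert-butyl hydroperoxide, CC(C)(C)OO
Why: Selenium dioxide allylic oxidation (ene reaction then 2,3-sigmatropic shift) selects the most electron-rich terminal olefin and its E methyl group, giving the E allylic alcohol.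

**Step 8**
Reactants: 15 (2E,6E,10E)-12-hydroxy-3,7,11-trimethyldodeca-2,6,10-trien-1-yl acetate
Product: 17 (2E,6E,10E)-12-chloro-3,7,11-trimethyldodeca-2,6,10-trien-1-yl acetate, via allylic mesylate 16 (not isolated)
Conditions: MsCl, 2,4,6-collidine, LiCl, DMF, 0 °C
Reagents that add atoms: lithium chloride, [Li+].[Cl-]; methanesulfonyl chloride, CS(=O)(=O)Cl
Why: Mesylation and SN2 displacement by chloride in the same pot give the primary allylic chloride without allylic transposition or loss of the E geometry.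

**Step 9**
Reactants: 17 (2E,6E,10E)-12-chloro-3,7,11-trimethyldodeca-2,6,10-trien-1-yl acetate
Product: 18 (2E,6E,10R)-3,7,10,11-tetramethyldodeca-2,6,11-trien-1-yl acetate
Conditions: MeMgBr (1.2 equiv, slow addition), CuBr·SMe2 (3 mol %), BINOL-derived phosphoramidite ligand (4 mol %), CH2Cl2, −78 °C
Reagents that add atoms: methylmagnesium bromide, C[Mg]Br
Why: Copper-catalysed asymmetric allylic alkylation (SN2') of a β-methyl allylic chloride delivers methyl to C10 under ligand control, setting 10R and unveiling the isopropenyl group, while the allylic acetate is left alone at −78 °C.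

**Step 10**
Reactants: 18 (2E,6E,10R)-3,7,10,11-tetramethyldodeca-2,6,11-trien-1-yl acetate
Product: 19 4,4,5,5-tetramethyl-2-[(2E,6E,10R)-3,7,10,11-tetramethyldodeca-2,6,11-trien-1-yl]-1,3,2-dioxaborolane
Conditions: B2pin2 (1.1 equiv), Pd2(dba)3 (2.5 mol %), DMSO, 50 °C
Reagents that add atoms: bis(pinacolato)diboron, CC1(C)OB(OC1(C)C)B1OC(C)(C)C(C)(C)O1
Why: Palladium-catalysed Miyaura-type borylation of the allylic acetate through a π-allyl complex puts boron on the primary terminus with retention of the 2E geometry; the remote C10 centre is untouched.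

**Step 11**
Reactants: 13 (3S)-3-methyl-5-[(1R,3R)-2,2,3-trimethyl-6-methylidenecyclohexyl]pentanal; 19 4,4,5,5-tetramethyl-2-[(2E,6E,10R)-3,7,10,11-tetramethyldodeca-2,6,11-trien-1-yl]-1,3,2-dioxaborolane
Product: 21 (3S,5R,6S,9E,13R)-6-ethenyl-3,6,10,13,14-pentamethyl-1-[(1R,3R)-2,2,3-trimethyl-6-methylidenecyclohexyl]pentadeca-9,14-dien-5-ol, via borate ester 20 (not isolated)
Conditions: (S)-TRIP (10 mol %), 4 Å molecular sieves, toluene, −20 °C to rt; then aq. NaHCO3
Reagents that add atoms: none
Why: Chiral phosphoric acid catalysed allylboration through a closed chair transition state: the catalyst sends the γ,γ-disubstituted E allyl boronate to the Si face of the aldehyde (5R) and the E geometry puts the chain equatorial and the methyl axial, so the quaternary centre forms as 6S (anti), with little influence from the β-stereocentre of 13.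

**Step 12**
Reactants: 21 (3S,5R,6S,9E,13R)-6-ethenyl-3,6,10,13,14-pentamethyl-1-[(1R,3R)-2,2,3-trimethyl-6-methylidenecyclohexyl]pentadeca-9,14-dien-5-ol
Product: 23 (3R,6E,10S,11E,13S)-10-ethenyl-2,3,6,10,13-pentamethyl-15-[(1R,3R)-2,2,3-trimethyl-6-methylidenecyclohexyl]pentadeca-1,6,11-triene, via sulfamate ester 22 (not isolated)
Conditions: Burgess reagent (2 equiv), toluene, rt then 70 °C
Reagents that add atoms: none
Why: Burgess dehydration (syn Ei elimination of the sulfamate) can only remove hydrogen from the CH2 side because the other neighbour is the quaternary carbon, and the bulk of that carbon enforces the E olefin; only the carbinol stereocentre is consumed.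

**Compound list**
1 | 1-bromo-2,3-dimethylbut-2-ene | BrCC(C)=C(C)C | starting material
2 | trimethyl(prop-1-yn-1-yl)silane | CC#C[Si](C)(C)C | starting material
3 | (5,6-dimethylhept-5-en-1-yn-1-yl)trimethylsilane | C[Si](C)(C)C#CCCC(C)=C(C)C | intermediate
4 | 5,6-dimethylhept-5-en-1-yne | C#CCCC(C)=C(C)C | intermediate
5 | but-3-en-2-one | C=CC(C)=O | starting material
6 | dimethyl[(1E)-2,5,6-trimethylhepta-1,5-dien-1-yl]alumane | C[Al](C)/C=C(\C)CCC(C)=C(C)C | intermediate
7 | (5E)-6,9,10-trimethylundeca-5,9-dien-2-one | CC(=O)CC/C=C(\C)CCC(C)=C(C)C | intermediate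
8 | diethyl (cyanomethyl)phosphonate | CCOP(=O)(CC#N)OCC | starting material
9 | (2E,6E)-3,7,10,11-tetramethyldodeca-2,6,10-trienenitrile | N#C/C=C(\C)CC/C=C(\C)CCC(C)=C(C)C | intermediate
10 | (2E)-3-methyl-5-[(1R,3R)-2,2,3-trimethyl-6-methylidenecyclohexyl]pent-2-enenitrile | N#C/C=C(\C)CC[C@@H]1C(=C)CC[C@@H](C)C1(C)C | intermediate
11 | (2E)-N-[bis(2-methylpropyl)alumanyl]-3-methyl-5-[(1R,3R)-2,2,3-trimethyl-6-methylidenecyclohexyl]pent-2-en-1-imine | CC(C)C[Al](CC(C)C)N=C/C=C(\C)CC[C@@H]1C(=C)CC[C@@H](C)C1(C)C | intermediate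
12 | (2E)-3-methyl-5-[(1R,3R)-2,2,3-trimethyl-6-methylidenecyclohexyl]pent-2-enal | O=C/C=C(\C)CC[C@@H]1C(=C)CC[C@@H](C)C1(C)C | intermediate
13 | (3S)-3-methyl-5-[(1R,3R)-2,2,3-trimethyl-6-methylidenecyclohexyl]pentanal | O=CC[C@@H](C)CC[C@@H]1C(=C)CC[C@@H](C)C1(C)C | intermediate
14 | (2E,6E)-3,7,11-trimethyldodeca-2,6,10-trien-1-yl acetate | CC(=O)OC/C=C(\C)CC/C=C(\C)CCC=C(C)C | starting material
15 | (2E,6E,10E)-12-hydroxy-3,7,11-trimethyldodeca-2,6,10-trien-1-yl acetate | CC(=O)OC/C=C(\C)CC/C=C(\C)CC/C=C(\C)CO | intermediate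
16 | (2E,6E,10E)-12-(methanesulfonyloxy)-3,7,11-trimethyldodeca-2,6,10-trien-1-yl acetate | CC(=O)OC/C=C(\C)CC/C=C(\C)CC/C=C(\C)COS(C)(=O)=O | intermediate
17 | (2E,6E,10E)-12-chloro-3,7,11-trimethyldodeca-2,6,10-trien-1-yl acetate | CC(=O)OC/C=C(\C)CC/C=C(\C)CC/C=C(\C)CCl | intermediate
18 | (2E,6E,10R)-3,7,10,11-tetramethyldodeca-2,6,11-trien-1-yl acetate | CC(=O)OC/C=C(\C)CC/C=C(\C)CC[C@@H](C)C(=C)C | intermediate
19 | 4,4,5,5-tetramethyl-2-[(2E,6E,10R)-3,7,10,11-tetramethyldodeca-2,6,11-trien-1-yl]-1,3,2-dioxaborolane | CC1(C)OB(C/C=C(\C)CC/C=C(\C)CC[C@@H](C)C(=C)C)OC1(C)C | intermediate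
20 | 2-{[(3S,5R,6S,9E,13R)-6-ethenyl-3,6,10,13,14-pentamethyl-1-[(1R,3R)-2,2,3-trimethyl-6-methylidenecyclohexyl]pentadeca-9,14-dien-5-yl]oxy}-4,4,5,5-tetramethyl-1,3,2-dioxaborolane | C=C[C@@](C)([C@H](OB2OC(C)(C)C(C)(C)O2)C[C@@H](C)CC[C@@H]1C(=C)CC[C@@H](C)C1(C)C)CC/C=C(\C)CC[C@@H](C)C(=C)C | intermediate
21 | (3S,5R,6S,9E,13R)-6-ethenyl-3,6,10,13,14-pentamethyl-1-[(1R,3R)-2,2,3-trimethyl-6-methylidenecyclohexyl]pentadeca-9,14-dien-5-ol | C=C[C@@](C)([C@H](O)C[C@@H](C)CC[C@@H]1C(=C)CC[C@@H](C)C1(C)C)CC/C=C(\C)CC[C@@H](C)C(=C)C | intermediate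
22 | methyl N-({[(3S,5R,6S,9E,13R)-6-ethenyl-3,6,10,13,14-pentamethyl-1-[(1R,3R)-2,2,3-trimethyl-6-methylidenecyclohexyl]pentadeca-9,14-dien-5-yl]oxy}sulfonyl)carbamate | C=C[C@@](C)([C@H](OS(=O)(=O)NC(=O)OC)C[C@@H](C)CC[C@@H]1C(=C)CC[C@@H](C)C1(C)C)CC/C=C(\C)CC[C@@H](C)C(=C)C | intermediate
23 | (3R,6E,10S,11E,13S)-10-ethenyl-2,3,6,10,13-pentamethyl-15-[(1R,3R)-2,2,3-trimethyl-6-methylidenecyclohexyl]pentadeca-1,6,11-triene | C=C[C@@](C)(/C=C/[C@@H](C)CC[C@@H]1C(=C)CC[C@@H](C)C1(C)C)CC/C=C(\C)CC[C@@H](C)C(=C)C | target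

**Total step count:** 12. **Longest linear sequence:** 8 (steps 1–6, then 11 and 12).

**Three steps most likely to fail**

Step 4 (the proposed new reaction). The risks are unassisted protonation of the C6=C7 olefin, termination to endocyclic olefins, acid isomerisation of the exocyclic olefin, and low enantioselectivity. The fallback uses known chemistry and sets the ring methyl centre before ring closure; it sets out from 18 and comes back to the route at 12. Compound 18 already carries the required R methyl centre from the copper-catalysed allylic alkylation. It is cyclised with a stoichiometric achiral Brønsted acid (chlorosulfonic acid, 2-nitropropane, −78 °C), the classical farnesyl-acetate-type monocyclisation started by protonation of the isopropenyl group; the allylic-acetate olefin is deactivated and stays open. This substrate-controlled closure gives a mixture of ring-olefin and 1,3-cis/trans isomers, from which (2E)-3-methyl-5-[(1R,3R)-2,2,3-trimethyl-6-methylidenecyclohexyl]pent-2-en-1-yl acetate F1 is isolated on AgNO3-impregnated silica. Methanolysis (K2CO3, MeOH) gives (2E)-3-methyl-5-[(1R,3R)-2,2,3-trimethyl-6-methylidenecyclohexyl]pent-2-en-1-ol F2, and MnO2 in CH2Cl2 oxidises it to 12. The price is low regio- and diastereoselectivity and consumption of 18, but every operation is precedented.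

Step 11. The risks are slow addition of the hindered γ,γ-disubstituted boronate and incomplete catalyst control at the quaternary centre. The fallback is a copper–NHC enantioselective allylic substitution, which also makes step 12 unnecessary; it sets out from 13 and 18 and comes back at 23.
- Aldehyde 13 is treated in one pot with nonafluorobutanesulfonyl fluoride and a phosphazene base in DMF. This passes through (3S)-3-methyl-5-[(1R,3R)-2,2,3-trimethyl-6-methylidenecyclohexyl]pent-1-en-1-yl nonafluorobutane-1-sulfonate F3 and gives the terminal alkyne (3S)-3-methyl-5-[(1R,3R)-2,2,3-trimethyl-6-methylidenecyclohexyl]pent-1-yne F4.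
- Hydroalumination of the alkyne (i-Bu2AlH, hexane, 55 °C) gives bis(2-methylpropyl)[(1E,3S)-3-methyl-5-[(1R,3R)-2,2,3-trimethyl-6-methylidenecyclohexyl]pent-1-en-1-yl]alumane F5.
- In parallel 18 is deacetylated (K2CO3, MeOH) to (2E,6E,10R)-3,7,10,11-tetramethyldodeca-2,6,11-trien-1-ol F6 and phosphorylated (ClP(O)(OEt)2, pyridine) to diethyl (2E,6E,10R)-3,7,10,11-tetramethyldodeca-2,6,11-trien-1-yl phosphate F7.
- The alane and the phosphate are joined with CuCl2·2H2O (2 mol %) and a chiral sulfonate-bearing imidazolinium NHC precursor in THF at −15 °C. SN2' attack of the alkenyl group creates the methyl/vinyl quaternary centre and the E disubstituted olefin in one step (the construction used for bakuchiol) and gives 23 directly.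

Step 12. The risks are ionisation of the sulfamate next to the vinyl-bearing quaternary carbon (homoallyl to cyclopropylcarbinyl rearrangement) and sluggish sulfamate formation at the hindered carbinol. The fallback is oxidation, enol triflate formation and reduction; it sets out from 21 and comes back at 23. Dess–Martin periodinane gives (3S,6S,9E,13R)-6-ethenyl-3,6,10,13,14-pentamethyl-1-[(1R,3R)-2,2,3-trimethyl-6-methylidenecyclohexyl]pentadeca-9,14-dien-5-one F8. KN(SiMe3)2 and PhNTf2 in THF at −78 °C convert it, through the Z enolate (only the CH2 side can enolise), into (3S,4Z,6S,9E,13R)-6-ethenyl-3,6,10,13,14-pentamethyl-1-[(1R,3R)-2,2,3-trimethyl-6-methylidenecyclohexyl]pentadeca-4,9,14-trien-5-yl trifluoromethanesulfonate F9. Pd(OAc)2, PPh3, n-Bu3N and HCO2H in DMF at 60 °C replace the triflate by hydrogen with retention and give the E olefin 23.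

**Further compounds**
F1 | step 4 | (2E)-3-methyl-5-[(1R,3R)-2,2,3-trimethyl-6-methylidenecyclohexyl]pent-2-en-1-yl acetate | CC(=O)OC/C=C(\C)CC[C@@H]1C(=C)CC[C@@H](C)C1(C)C
F2 | step 4 | (2E)-3-methyl-5-[(1R,3R)-2,2,3-trimethyl-6-methylidenecyclohexyl]pent-2-en-1-ol | OC/C=C(\C)CC[C@@H]1C(=C)CC[C@@H](C)C1(C)C
F3 | step 11 | (3S)-3-methyl-5-[(1R,3R)-2,2,3-trimethyl-6-methylidenecyclohexyl]pent-1-en-1-yl nonafluorobutane-1-sulfonate | FC(F)(F)C(F)(F)C(F)(F)C(F)(F)S(=O)(=O)OC=C[C@@H](C)CC[C@@H]1C(=C)CC[C@@H](C)C1(C)C
F4 | step 11 | (3S)-3-methyl-5-[(1R,3R)-2,2,3-trimethyl-6-methylidenecyclohexyl]pent-1-yne | C#C[C@@H](C)CC[C@@H]1C(=C)CC[C@@H](C)C1(C)C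
F5 | step 11 | bis(2-methylpropyl)[(1E,3S)-3-methyl-5-[(1R,3R)-2,2,3-trimethyl-6-methylidenecyclohexyl]pent-1-en-1-yl]alumane | CC(C)C[Al](CC(C)C)/C=C/[C@@H](C)CC[C@@H]1C(=C)CC[C@@H](C)C1(C)C
F6 | step 11 | (2E,6E,10R)-3,7,10,11-tetramethyldodeca-2,6,11-trien-1-ol | OC/C=C(\C)CC/C=C(\C)CC[C@@H](C)C(=C)C
F7 | step 11 | diethyl (2E,6E,10R)-3,7,10,11-tetramethyldodeca-2,6,11-trien-1-yl phosphate | CCOP(=O)(OCC)OC/C=C(\C)CC/C=C(\C)CC[C@@H](C)C(=C)C
F8 | step 12 | (3S,6S,9E,13R)-6-ethenyl-3,6,10,13,14-pentamethyl-1-[(1R,3R)-2,2,3-trimethyl-6-methylidenecyclohexyl]pentadeca-9,14-dien-5-one | C=C[C@@](C)(C(=O)C[C@@H](C)CC[C@@H]1C(=C)CC[C@@H](C)C1(C)C)CC/C=C(\C)CC[C@@H](C)C(=C)C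
F9 | step 12 | (3S,4Z,6S,9E,13R)-6-ethenyl-3,6,10,13,14-pentamethyl-1-[(1R,3R)-2,2,3-trimethyl-6-methylidenecyclohexyl]pentadeca-4,9,14-trien-5-yl trifluoromethanesulfonate | C=C[C@@](C)(/C(OS(=O)(=O)C(F)(F)F)=C/[C@@H](C)CC[C@@H]1C(=C)CC[C@@H](C)C1(C)C)CC/C=C(\C)CC[C@@H](C)C(=C)C
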